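## Structural features

The target is a cis-fused perhydroazulene (azulene numbering: C1 quaternary methyl carbon, C3a and C8a ring fusion, C4 gem-dimethyl carbon, C8 bearing the exocyclic methylene) joined by the single bond C1–C8′ to a 2,7-dioxabicyclo[3.2.1]octan-3-one (primed numbering: C1′ acetal carbon, O2′–C3′ lactone, C4′ acetoxy carbon, C5′ bridgehead, C6′ carrying CO2Me, O7′, C8′ one-carbon bridge). Its eight stereocentres form one unbroken chain: C3a, C8a and C1 on the cyclopentane, then C8′, flanked by C1′ and C5′, and C5′ flanked by C4′ and C6′. The ring-fusion hydrogens are cis to each other and to the C1–C8′ bond, so the seven-membered ring lies on the face of the C1 methyl group. At C8′ the carbobicycle points over the lactone bridge, the C6′ ester is exo, and the C4′ acetate lies on the side of the O7′–C6′ bridge. Fragile groups are the acylal C1′ (acid, base and nucleophiles), the α-acetoxy lactone, the ester α to an ether oxygen (epimerisable), and the exocyclic 1,1-disubstituted alkene (strong acid, hydrogenation). The real difficulty is twofold: fixing C3a relative to the remote quaternary C1, and controlling C8′, a planar centre in any bond-forming step, right beside that quaternary carbon. The key step exploits the fact that C4 is bonded to C3a and C8 to C8a: C7–C8–C8a–C3a is a 2-oxygenated diene built on the cyclopentene, and C4–C5–C6 is a prenyl-type three-carbon unit.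

## Logic of the disconnections

In 32 the acetate C–O bond and then the C4′–O bond of 31 are cut, leading to 30. Oxygen is introduced last because only on the rigid bicycle is one face of C4′ covered by the carbobicycle. The gain is the removal of the most labile group and one stereocentre. The demand is that the lactone enolate of 30 forms in preference to the ester enolate and is oxidised before the acylal fragments.

In 30 the lactone bond C1′–O2′ is cut and C8′ is released as an sp2 carbon, leading through 29 and 28 to 27. The reason is that C8′ next to a quaternary carbon cannot be trusted to form correctly in a C–C bond-forming step, but can be set by protonation while the lactone closes. The bicycle is reduced to a monocyclic tetrahydrofuran whose C8′ and C1′ configurations are irrelevant. The forward step must deliver the proton so that the carbobicycle ends over the lactone bridge, under acid mild enough for the exocyclic alkene.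

In 27 the C8′–C5′ bond is cut (radical 5-exo closure), giving 26. The ring is opened to an acyclic mixed acetal. The demand is that the new C5′ arm forms trans to the C6′ ester.

In 26 the acetal bond C1′–O7′ and the C8′–Br bond are cut, giving 22 and 25. The route becomes convergent, and all carbons of the heterocycle sit in one small chiral fragment. The demand is chemoselective bromination of the enol ether in the presence of the methylene group.

In 25 the C4′=C5′ double bond is cut (cross-metathesis), giving 23 and 24. The C6′ stereocentre then comes from a four-carbon hydroxy ester. The demand is E-selective coupling without isomerisation of the allylic alcohol.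

In 22 the enol ether double bond is retraced to the acetal of 21, and the exocyclic C=C of 21 to the ketone of 20. Both alkenes are thus held as robust functions until late. The demand is a non-basic methylenation of a hindered, enolisable ketone that leaves C8a untouched.

In 20 the C6–H bond is retraced to the C6 carboxyl group of 18 (via 19), the C5–C6 single bond to the enoate of 17, and the C8a–H bond with the C8 carbonyl to the silyl enol ether of 16. The ester is only the acceptor group of the carbenoid and must be deleted. This leads back to the direct annulation product. The demands are protonation of C8a on the face of H-3a and neutral conditions throughout.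

In 16 the bonds C4–C3a and C6–C7 are cut (formal [4+3], via 15), giving 11 and 14. The seven-membered ring and C3a arise in one operation from a cyclopentene and a five-carbon diazo ester. The demands are attack on the methyl face of the diene, a cis-divinylcyclopropane, and a Cope step with a fully substituted terminus.

In 11 the Si–O bond is cut to give 10, and in 10 the bond between the ring and the acetyl carbon is cut (cross-coupling via 9), giving 7 and 8. The diene is reduced to an enol triflate and a two-carbon stannane. The demands are enolisation at the methyl group and survival of the acetal.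

In 7 the acetal is retraced through 6 to the terminal alkene of 5 (one carbon lost), and the C–OTf bond of 5 to the ketone of 4. The side chain thus arrives at the aldehyde oxidation level in one step. The demand is that ozone selects the terminal alkene over the triflate-bearing one.

In 4 the bond from the quaternary carbon to the allyl group is cut (decarboxylative allylation of 3), and 3 is cut at the enol C–O bond to 1 and 2. The quaternary stereocentre then comes from a racemic ketone. The demands are enantioselection at a five-membered enolate and regioselective formation of the tetrasubstituted enol carbonate.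

In 14 the C=N2 unit is removed to give 13, and the benzyl C–O bond of 13 is cut to give 12. The benzyl ester is chosen so that one later hydrogenation frees the acid. The demand is that 14 is used as soon as it is made.

## Other disconnections considered

Alternative 1: The cut is the C8′–C5′ bond of the tetrahydrofuran. In the forward step a tin radical abstracts bromine from a mixed bromoacetal (compound 26 of this route), and the C8′ radical closes 5-exo onto the γ-alkoxy enoate to give A1. In its favour, it joins the carbobicycle to a single fragment holding every heterocycle carbon, runs under neutral conditions that the exocyclic alkene tolerates, and should set C5′ trans to the C6′ ester through a chair-like transition state. Against it, A1 needs the quaternary substituent at C8′ cis to the new acetic ester arm, which is the contra-steric outcome for a radical carrying a tertiary alkyl group. As the centrepiece of a plan it also leaves the three contiguous stereocentres of the hydroazulene unsolved. In comparison, the two plans are complementary: the chosen route uses this same closure as step 17, but does not rely on its outcome at C8′, which is reset in step 18. On convergence, functional-group tolerance and step count for the heterocycle the alternative is the equal of the chosen plan, and a 5-exo radical closure is mechanistically at least as dependable as a carbenoid cascade. It is weaker only because the step that would carry the strategy controls the easy stereocentre and none of the hard ones.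

Alternative 2: The cuts are C8′–C5′ and the C–O bond at the carbinol carbon next to C5′, with C4′, C5′, C6′ and both carboxyl carbons drawn from a cyclopentenone. In the forward step the lithium enolate of ester A2 would add to silyloxycyclopentenone A3 anti to the silyloxy group, and the resulting ketone enolate would be hydroxylated by an N-sulfonyloxaziridine anti to the new chain, giving A4. In its favour, three contiguous stereocentres are set in one flask by cyclic trans,trans induction from a chiron available in both enantiomers, and the all-trans cyclopentane maps exactly onto the arrangement at C4′, C5′ and C6′. Against it, C8′ is formed in an open transition state between a neopentyl-type enolate and the enone. After the key step the ring must be cleaved and three carboxyl-level carbons differentiated, including reduction of the C8′ ester to the aldehyde level. In comparison, the alternative is better than the chosen plan in stereocontrol of C4′ to C6′, where the chosen route needs a separate enolate oxidation. It is equal in mechanistic reliability (ionic against radical). It is clearly worse in step economy after the union. Structurally it replaces only the endgame: A2 could be supplied by the same [4+3] annulation with the side chain oxidised instead of acetalised.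

Alternative 3: The cuts are the ring-fusion bond C3a–C8a and the C4–C5 bond. In the forward step irradiation of enol A5 would add the enol double bond to the tethered trisubstituted alkene, and retro-aldol opening of the cyclobutanol would give dione A6. In its favour, it needs no diazo compound and no rhodium (better than the chosen plan on safety and cost), it forms the seven-membered ring and the cis ring fusion in one operation, and it leaves no ester to delete. It builds two skeletal bonds and one ring, which is equal to the chosen step. Against it, A6 carries an extra ketone at C5 beside the gem-dimethyl carbon that must be told apart from the C8 ketone and removed. The face of the cycloaddition is decided only by the acyclic quaternary carbon, whose methyl and ester arms differ little, and no catalyst can override this. A5, with a quaternary carbon on C2 of the dione, is itself hard to make. In comparison, the removal of the C5 ketone costs about as many steps as the removal of the ester in the chosen plan, so step economy is roughly equal. The chosen plan is stronger in that the face selection can be put under catalyst control.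

Key step: step 9

Assumption: methyl (R)-2-hydroxybut-3-enoate (23) is taken as a purchasable enantiopure building block; the (R)-oxynitrilase cyanohydrin of acrolein followed by Pinner methanolysis is the known access.

Az in the names below is the 1,4,4-trimethyl-8-methylenedecahydroazulen-1-yl group, cis-fused, with H-3a and H-8a trans to the C1 methyl group, as in the target.

## Steps

Step 1
Reactants: 1 2-methylcyclopentan-1-one (racemic); 2 allyl chloroformate
Product: 3 allyl 2-methylcyclopent-1-en-1-yl carbonate
Conditions: KOt-Bu, DMF, 23 °C; then 2, −40 → 0 °C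
Reagents that add atoms: none
Why: The alkoxide equilibrates the enolates toward the tetrasubstituted one, which is O-acylated by the chloroformate (enol carbonate formation); the minor regioisomer would be removed by chromatography.

Step 2
Reactants: 3 allyl 2-methylcyclopent-1-en-1-yl carbonate
Product: 4 (S)-2-allyl-2-methylcyclopentan-1-one
Conditions: Pd2(dba)3 (2.5 mol %), (S)-t-Bu-PHOX (6 mol %), THF, 25 °C
Reagents that add atoms: none
Why: Decarboxylative asymmetric allylic alkylation (Tsuji type): zerovalent palladium ionises the carbonate, CO2 is lost and the enolate recombines with the allyl unit inside the chiral phosphinooxazoline pocket. The (S)-ligand should give the (S)-ketone by analogy with six-membered enolates; this sets the quaternary centre C1.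

Step 3
Reactants: 4 (S)-2-allyl-2-methylcyclopentan-1-one
Product: 5 (S)-5-allyl-5-methylcyclopent-1-en-1-yl trifluoromethanesulfonate
Conditions: KN(SiMe3)2, THF, −78 °C; PhNTf2, −78 → 0 °C
Reagents that add atoms: N-phenylbis(trifluoromethanesulfonimide), O=S(=O)(N(c1ccccc1)S(=O)(=O)C(F)(F)F)C(F)(F)F
Why: Only one α-carbon carries hydrogen, so enolate formation and O-sulfonylation (enol triflate formation) are regiochemically unambiguous.

Step 4
Reactants: 5 (S)-5-allyl-5-methylcyclopent-1-en-1-yl trifluoromethanesulfonate
Product: 7 (S)-5-(2,2-dimethoxyethyl)-5-methylcyclopent-1-en-1-yl trifluoromethanesulfonate, via aldehyde 6 (not isolated)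
Conditions: O3, CH2Cl2/MeOH, −78 °C; Me2S, −78 → 23 °C; then HC(OMe)3, TsOH·H2O (cat.), 23 °C
Reagents that add atoms: trimethyl orthoformate, COC(OC)OC; methanol, CO
Why: Ozonolysis with reductive work-up; ozone attacks the electron-rich monosubstituted alkene far faster than the triflate-deactivated ring alkene. Acid-catalysed acetalisation of 6 in the same flask stores the side chain at the aldehyde oxidation level needed later.

Step 5
Reactants: 7 (S)-5-(2,2-dimethoxyethyl)-5-methylcyclopent-1-en-1-yl trifluoromethanesulfonate; 8 tributyl(1-ethoxyvinyl)stannane
Product: 10 1-[(S)-5-(2,2-dimethoxyethyl)-5-methylcyclopent-1-en-1-yl]ethan-1-one, via ethoxydiene 9 (not isolated)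
Conditions: Pd(PPh3)4 (5 mol %), LiCl, THF, 65 °C; then 0.1 M aq. HCl, THF, 0 °C, brief
Reagents that add atoms: water, O
Why: Stille coupling of the enol triflate (chloride assists transmetallation) gives 2-ethoxydiene 9. Its enol ether is hydrolysed by very dilute acid far faster than the dimethyl acetal.

Step 6
Reactants: 10 1-[(S)-5-(2,2-dimethoxyethyl)-5-methylcyclopent-1-en-1-yl]ethan-1-one
Product: 11 tert-butyl({1-[(S)-5-(2,2-dimethoxyethyl)-5-methylcyclopent-1-en-1-yl]vinyl}oxy)dimethylsilane
Conditions: LiN(i-Pr)2, THF, −78 °C; TBSCl, DMPU, −78 → 0 °C
Reagents that add atoms: tert-butyldimethylsilyl chloride, CC(C)(C)[Si](C)(C)Cl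
Why: Kinetic deprotonation at the methyl group (cross-conjugated dienolate) and O-silylation give the 2-silyloxydiene. Basic conditions are chosen because a silyl triflate could ionise the acetal and trigger an intramolecular Mukaiyama aldol reaction.

Step 7
Reactants: 12 4-methylpent-3-enoic acid
Product: 13 benzyl 4-methylpent-3-enoate
Conditions: BnBr, K2CO3, DMF, 23 °C
Reagents that add atoms: benzyl bromide, BrCc1ccccc1
Why: O-Alkylation of the carboxylate (SN2) under mild base leaves the β,γ-double bond in place.

Step 8
Reactants: 13 benzyl 4-methylpent-3-enoate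
Product: 14 benzyl 2-diazo-4-methylpent-3-enoate
Conditions: 4-acetamidobenzenesulfonyl azide, DBU, MeCN, 0 °C; used at once
Reagents that add atoms: 4-acetamidobenzenesulfonyl azide, CC(=O)Nc1ccc(cc1)S(=O)(=O)N=[N+]=[N-]
Why: Deprotonative diazo transfer (Regitz type) to the α-position activated by the ester and the alkene. Vinyldiazo esters cyclise to pyrazoles on standing, so 14 is kept cold and used directly.

Step 9
Reactants: 11 tert-butyl({1-[(S)-5-(2,2-dimethoxyethyl)-5-methylcyclopent-1-en-1-yl]vinyl}oxy)dimethylsilane; 14 benzyl 2-diazo-4-methylpent-3-enoate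
Product: 16 benzyl 8-(tert-butyldimethylsilyloxy)-1-(2,2-dimethoxyethyl)-1,4,4-trimethyl-1,2,3,3a,4,7-hexahydroazulene-6-carboxylate (H-3a trans to the C1 methyl), via divinylcyclopropane 15 (not isolated)
Conditions: Rh2(R-DOSP)4 (1 mol %), hexanes, −40 → 23 °C, 14 added over 2 h; then toluene, 80 °C
Reagents that add atoms: none
Why: The dirhodium tetraprolinate decomposes 14 to a donor/acceptor rhodium vinylcarbenoid, which adds in a concerted, asynchronous way to the electron-rich siloxyvinyl group of 11 (terminal CH2 first) and gives cyclopropane 15 with the 2-methylpropenyl and cyclopentenyl groups cis. 15 then undergoes the Cope rearrangement of a cis-divinylcyclopropane through a boat transition state, so the net result is a suprafacial formal [4+3] annulation; the closest known reaction type is this same tandem cyclopropanation/Cope rearrangement of vinylcarbenoids with 2-silyloxy-1,3-dienes. The seven-membered ring is closed by the [3,3]-sigmatropic shift, in which the C4–C3a bond forms as the cyclopropane bond between the oxygenated and the ester-bearing carbon breaks, while the C6–C7 bond stems from the cyclopropanation. The only new stereocentre, C3a, is fixed by the face of the siloxyvinyl group that the carbenoid attacks, because the boat Cope step hands the three-carbon unit to the same face of the s-cis diene. The quaternary C1 lies far from the point of attack and gives only weak bias, so the chiral catalyst is relied on; its usual model (ester trans to the alkene substituent, end-on approach) puts the cyclopropane on the methyl face of the cyclopentene, anti to the acetal arm, for the (R)-catalyst. Chemoselectivity for the siloxy alkene over the trisubstituted ring alkene follows from its higher electron density and free terminus, and the hydrocarbon solvent together with the fully substituted vinyl terminus disfavours zwitterionic [3+2] pathways. One methyl group of the prenyl terminus is forced over the cyclopropane in the boat transition state, which is why a warming period is planned.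

Step 10
Reactants: 16 benzyl 8-(tert-butyldimethylsilyloxy)-1-(2,2-dimethoxyethyl)-1,4,4-trimethyl-1,2,3,3a,4,7-hexahydroazulene-6-carboxylate
Product: 17 benzyl 1-(2,2-dimethoxyethyl)-1,4,4-trimethyl-8-oxo-1,2,3,3a,4,7,8,8a-octahydroazulene-6-carboxylate (cis-fused; H-3a and H-8a trans to the C1 methyl)
Conditions: Bu4NF, AcOH (1:1), THF, −20 → 0 °C
Reagents that add atoms: none
Why: Fluoride cleaves the silyl enol ether and the enolate is protonated by acetic acid at C8a from the face of H-3a, opposite the quaternary C4 on the neighbouring carbon, which should give the cis-fused ketone. The buffered medium avoids later epimerisation and leaves the acetal and the enoate untouched.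

Step 11
Reactants: 17 benzyl 1-(2,2-dimethoxyethyl)-1,4,4-trimethyl-8-oxo-1,2,3,3a,4,7,8,8a-octahydroazulene-6-carboxylate
Product: 18 1-(2,2-dimethoxyethyl)-1,4,4-trimethyl-8-oxodecahydroazulene-6-carboxylic acid (cis-fused; both C6 epimers)
Conditions: H2 (3 atm), Pd/C, EtOAc, 23 °C
Reagents that add atoms: none
Why: Heterogeneous hydrogenation reduces the conjugated alkene and hydrogenolyses the benzyl ester in one neutral operation. The configuration at C6 is irrelevant because that carbon loses its carboxyl group next.

Step 12
Reactants: 18 1-(2,2-dimethoxyethyl)-1,4,4-trimethyl-8-oxodecahydroazulene-6-carboxylic acid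
Product: 20 1-(2,2-dimethoxyethyl)-1,4,4-trimethyldecahydroazulen-8-one (cis-fused; numbering of 17 kept), via thiohydroxamate ester 19 (not isolated)
Conditions: N-hydroxypyridine-2-thione, DCC, DMAP (cat.), CH2Cl2, 23 °C, dark; then t-BuSH, hν (tungsten lamp), 23 °C
Reagents that add atoms: none
Why: Barton decarboxylation: ester 19 fragments under light to CO2 and the secondary C6 radical, which takes hydrogen from the thiol. The neutral conditions spare the acetal and the epimerisable C8a.

Step 13
Reactants: 20 1-(2,2-dimethoxyethyl)-1,4,4-trimethyldecahydroazulen-8-one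
Product: 21 1-(2,2-dimethoxyethyl)-1,4,4-trimethyl-8-methylenedecahydroazulene (cis-fused)
Conditions: Cp2TiMe2, toluene, 70 °C, dark
Reagents that add atoms: dimethyltitanocene, C[Ti](C)(C1C=CC=C1)C1C=CC=C1
Why: Petasis methylenation: the thermally formed titanocene methylidene is non-basic and olefinates hindered, enolisable ketones by cycloaddition and cycloreversion, so C8a keeps its configuration. No ester is left to compete.

Step 14
Reactants: 21 1-(2,2-dimethoxyethyl)-1,4,4-trimethyl-8-methylenedecahydroazulene
Product: 22 1-[(E)-2-methoxyvinyl]-1,4,4-trimethyl-8-methylenedecahydroazulene (cis-fused; any Z isomer is equally usable)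
Conditions: TMSOTf, i-Pr2NEt, CH2Cl2, −20 → 23 °C
Reagents that add atoms: none
Why: The silyl triflate ionises the acetal to an oxocarbenium ion, which the amine deprotonates at the only neighbouring CH2 (acetal-to-enol-ether elimination). No protic acid is present, so the exocyclic alkene is safe.

Step 15
Reactants: 23 methyl (R)-2-hydroxybut-3-enoate; 24 tert-butyl acrylate
Product: 25 1-tert-butyl 5-methyl (4R,2E)-4-hydroxypent-2-enedioate
Conditions: second-generation Hoveyda–Grubbs catalyst (3 mol %), 24 (3 equiv), CH2Cl2, 40 °C
Reagents that add atoms: none
Why: Cross-metathesis of a terminal allylic alcohol with an acrylate in excess is E-selective and does not touch the carbinol stereocentre, which becomes C6′.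

Step 16
Reactants: 22 1-[(E)-2-methoxyvinyl]-1,4,4-trimethyl-8-methylenedecahydroazulene; 25 1-tert-butyl 5-methyl (4R,2E)-4-hydroxypent-2-enedioate
Product: 26 1-tert-butyl 5-methyl (4R,2E)-4-(2-Az-2-bromo-1-methoxyethoxy)pent-2-enedioate (epimers at the bromo and acetal carbons)
Conditions: NBS, 25 (2 equiv), NaHCO3, CH2Cl2, −40 → 0 °C
Reagents that add atoms: N-bromosuccinimide, O=C1CCC(=O)N1Br
Why: Haloacetalisation: the enol ether, far more nucleophilic than the methylene group, is brominated at C8′ and the oxocarbenium ion is trapped by alcohol 25. The configurations at C8′ and C1′ are of no consequence.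

Step 17
Reactants: 26 1-tert-butyl 5-methyl (4R,2E)-4-(2-Az-2-bromo-1-methoxyethoxy)pent-2-enedioate
Product: 27 methyl (2R)-4-Az-3-(2-tert-butoxy-2-oxoethyl)-5-methoxytetrahydrofuran-2-carboxylate (2,3-trans; epimers at C4 and C5)
Conditions: Bu3SnH (slow addition), AIBN (cat.), benzene, 80 °C
Reagents that add atoms: none
Why: Ueno–Stork cyclisation: the C8′ radical adds 5-exo-trig to the enoate β-carbon through a chair-like transition state with the C6′ ester pseudo-equatorial, which places the new C5′ arm trans to it. The α-ester radical is then reduced by the stannane.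

Step 18
Reactants: 27 methyl (2R)-4-Az-3-(2-tert-butoxy-2-oxoethyl)-5-methoxytetrahydrofuran-2-carboxylate
Product: 30 methyl (6R)-8-Az-3-oxo-2,7-dioxabicyclo[3.2.1]octane-6-carboxylate (Az over the lactone bridge; ester exo), via dihydrofuran silyl ester 28 (not isolated), via dihydrofuran acid 29 (not isolated)
Conditions: TMSOTf, i-Pr2NEt, CH2Cl2, −20 → 23 °C; pH 7 buffer; then PPTS (cat.), CH2Cl2, 23 °C
Reagents that add atoms: none
Why: The silyl triflate and amine turn the tert-butyl ester into a silyl ester and the cyclic acetal into the enol ether (28), which erases C8′ and C1′. After hydrolysis to 29, mild acid adds the carboxylic acid across the enol ether, as in tetrahydropyranyl ester formation: C8′ is protonated anti to the C5′ arm and the δ-lactone closes on the face of that arm. The epimeric cation would press the carbobicycle against the exo ester in the bicycle and can revert through the enol ether.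

Step 19
Reactants: 30 methyl (6R)-8-Az-3-oxo-2,7-dioxabicyclo[3.2.1]octane-6-carboxylate
Product: 31 methyl (6R)-8-Az-4-hydroxy-3-oxo-2,7-dioxabicyclo[3.2.1]octane-6-carboxylate (hydroxyl on the side of the O7–C6 bridge)
Conditions: KN(SiMe3)2, THF, −78 °C; 2-(phenylsulfonyl)-3-phenyloxaziridine, −78 °C; aq. NH4Cl
Reagents that add atoms: 2-(phenylsulfonyl)-3-phenyloxaziridine, O=S(=O)(N1OC1c1ccccc1)c1ccccc1
Why: Enolate hydroxylation: the lactone α-CH2 is more acidic and more accessible than the α-alkoxy ester C–H, and its enolate is oxidised from the face away from the carbobicycle, which sits axially over the other face. This gives the equatorial C4′ alcohol of the target.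

Step 20
Reactants: 31 methyl (6R)-8-Az-4-hydroxy-3-oxo-2,7-dioxabicyclo[3.2.1]octane-6-carboxylate
Product: 32 CNP0215240.1, methyl (6R)-4-acetoxy-8-Az-3-oxo-2,7-dioxabicyclo[3.2.1]octane-6-carboxylate
Conditions: Ac2O, pyridine, DMAP (cat.), CH2Cl2, 0 → 23 °C
Reagents that add atoms: acetic anhydride, CC(=O)OC(C)=O
Why: DMAP-catalysed acylation of the secondary alcohol; the mild base leaves the acylal and the ester stereocentre intact.

## Compound list

1 | 2-methylcyclopentan-1-one (racemic) | CC1CCCC1=O | starting material
2 | allyl chloroformate | C=CCOC(Cl)=O | starting material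
3 | allyl 2-methylcyclopent-1-en-1-yl carbonate | C=CCOC(=O)OC1=C(C)CCC1 | intermediate
4 | (S)-2-allyl-2-methylcyclopentan-1-one | O=C1CCC[C@@]1(C)CC=C | intermediate
5 | (S)-5-allyl-5-methylcyclopent-1-en-1-yl trifluoromethanesulfonate | O=S(=O)(OC1=CCC[C@@]1(C)CC=C)C(F)(F)F | intermediate
6 | (S)-5-methyl-5-(2-oxoethyl)cyclopent-1-en-1-yl trifluoromethanesulfonate | O=S(=O)(OC1=CCC[C@@]1(C)CC=O)C(F)(F)F | intermediate
7 | (S)-5-(2,2-dimethoxyethyl)-5-methylcyclopent-1-en-1-yl trifluoromethanesulfonate | O=S(=O)(OC1=CCC[C@@]1(C)CC(OC)OC)C(F)(F)F | intermediate
8 | tributyl(1-ethoxyvinyl)stannane | CCCC[Sn](CCCC)(CCCC)C(=C)OCC | starting material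
9 | (S)-5-(2,2-dimethoxyethyl)-1-(1-ethoxyvinyl)-5-methylcyclopent-1-ene | C=C(OCC)C1=CCC[C@@]1(C)CC(OC)OC | intermediate
10 | 1-[(S)-5-(2,2-dimethoxyethyl)-5-methylcyclopent-1-en-1-yl]ethan-1-one | CC(=O)C1=CCC[C@@]1(C)CC(OC)OC | intermediate
11 | tert-butyl({1-[(S)-5-(2,2-dimethoxyethyl)-5-methylcyclopent-1-en-1-yl]vinyl}oxy)dimethylsilane | C=C(O[Si](C)(C)C(C)(C)C)C1=CCC[C@@]1(C)CC(OC)OC | intermediate
12 | 4-methylpent-3-enoic acid | CC(C)=CCC(=O)O | starting material
13 | benzyl 4-methylpent-3-enoate | CC(C)=CCC(=O)OCc1ccccc1 | intermediate
14 | benzyl 2-diazo-4-methylpent-3-enoate | CC(C)=CC(=[N+]=[N-])C(=O)OCc1ccccc1 | intermediate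
15 | benzyl 2-(tert-butyldimethylsilyloxy)-2-[(S)-5-(2,2-dimethoxyethyl)-5-methylcyclopent-1-en-1-yl]-1-(2-methylprop-1-en-1-yl)cyclopropane-1-carboxylate (alkenyl groups cis) | O=C(OCc1ccccc1)[C@@]2(C=C(C)C)C[C@]2(O[Si](C)(C)C(C)(C)C)C3=CCC[C@@]3(C)CC(OC)OC | intermediate
16 | benzyl 8-(tert-butyldimethylsilyloxy)-1-(2,2-dimethoxyethyl)-1,4,4-trimethyl-1,2,3,3a,4,7-hexahydroazulene-6-carboxylate | O=C(OCc1ccccc1)C1=CC(C)(C)[C@@H]2CC[C@@](C)(CC(OC)OC)C2=C(O[Si](C)(C)C(C)(C)C)C1 | intermediate
17 | benzyl 1-(2,2-dimethoxyethyl)-1,4,4-trimethyl-8-oxo-1,2,3,3a,4,7,8,8a-octahydroazulene-6-carboxylate (cis-fused) | O=C1CC(C(=O)OCc3ccccc3)=CC(C)(C)[C@@H]2CC[C@@](C)(CC(OC)OC)[C@H]12 | intermediate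
18 | 1-(2,2-dimethoxyethyl)-1,4,4-trimethyl-8-oxodecahydroazulene-6-carboxylic acid (C6 epimers) | O=C1CC(C(=O)O)CC(C)(C)[C@@H]2CC[C@@](C)(CC(OC)OC)[C@H]12 | intermediate
19 | 2-thioxopyridin-1(2H)-yl ester of 18 | O=C1CC(C(=O)ON3C=CC=CC3=S)CC(C)(C)[C@@H]2CC[C@@](C)(CC(OC)OC)[C@H]12 | intermediate
20 | 1-(2,2-dimethoxyethyl)-1,4,4-trimethyldecahydroazulen-8-one (cis-fused) | O=C1CCCC(C)(C)[C@@H]2CC[C@@](C)(CC(OC)OC)[C@H]12 | intermediate
21 | 1-(2,2-dimethoxyethyl)-1,4,4-trimethyl-8-methylenedecahydroazulene (cis-fused) | C=C1CCCC(C)(C)[C@@H]2CC[C@@](C)(CC(OC)OC)[C@H]12 | intermediate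
22 | 1-[(E)-2-methoxyvinyl]-1,4,4-trimethyl-8-methylenedecahydroazulene (cis-fused) | C=C1CCCC(C)(C)[C@@H]2CC[C@@](C)(/C=C/OC)[C@H]12 | intermediate
23 | methyl (R)-2-hydroxybut-3-enoate | COC(=O)[C@H](O)C=C | starting material
24 | tert-butyl acrylate | C=CC(=O)OC(C)(C)C | starting material
25 | 1-tert-butyl 5-methyl (4R,2E)-4-hydroxypent-2-enedioate | COC(=O)[C@H](O)/C=C/C(=O)OC(C)(C)C | intermediate
26 | 1-tert-butyl 5-methyl (4R,2E)-4-(2-Az-2-bromo-1-methoxyethoxy)pent-2-enedioate (epimers at CHBr and acetal carbon) | C=C1CCCC(C)(C)[C@@H]2CC[C@@](C)(C(Br)C(OC)O[C@H](/C=C/C(=O)OC(C)(C)C)C(=O)OC)[C@H]12 | intermediate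
27 | methyl (2R)-4-Az-3-(2-tert-butoxy-2-oxoethyl)-5-methoxytetrahydrofuran-2-carboxylate (2,3-trans; epimers at C4 and C5) | C=C1CCCC(C)(C)[C@@H]2CC[C@@](C)(C3C(OC)O[C@@H](C(=O)OC)[C@@H]3CC(=O)OC(C)(C)C)[C@H]12 | intermediate
28 | methyl (2R)-4-Az-3-[2-oxo-2-(trimethylsilyloxy)ethyl]-2,3-dihydrofuran-2-carboxylate (2,3-trans) | C=C1CCCC(C)(C)[C@@H]2CC[C@@](C)(C3=CO[C@@H](C(=O)OC)[C@@H]3CC(=O)O[Si](C)(C)C)[C@H]12 | intermediate
29 | 2-[(2R)-4-Az-2-(methoxycarbonyl)-2,3-dihydrofuran-3-yl]acetic acid (2,3-trans) | C=C1CCCC(C)(C)[C@@H]2CC[C@@](C)(C3=CO[C@@H](C(=O)OC)[C@@H]3CC(=O)O)[C@H]12 | intermediate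
30 | methyl (6R)-8-Az-3-oxo-2,7-dioxabicyclo[3.2.1]octane-6-carboxylate | C=C1CCCC(C)(C)[C@@H]2CC[C@@](C)([C@@H]3[C@@H]4OC(=O)C[C@H]3[C@H](C(=O)OC)O4)[C@H]12 | intermediate
31 | methyl (6R)-8-Az-4-hydroxy-3-oxo-2,7-dioxabicyclo[3.2.1]octane-6-carboxylate | C=C1CCCC(C)(C)[C@@H]2CC[C@@](C)([C@@H]3[C@@H]4OC(=O)[C@@H](O)[C@H]3[C@H](C(=O)OC)O4)[C@H]12 | intermediate
32 | CNP0215240.1, methyl (6R)-4-acetoxy-8-Az-3-oxo-2,7-dioxabicyclo[3.2.1]octane-6-carboxylate | C=C1CCCC(C)(C)[C@@H]2CC[C@@](C)([C@@H]3[C@@H]4OC(=O)[C@@H](OC(C)=O)[C@H]3[C@H](C(=O)OC)O4)[C@H]12 | target

## Step count and least certain steps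

Total step count: 20. Longest linear sequence: 17 steps (from 1 to 32 through steps 1–6, 9–14 and 16–20). Steps 7–8 and step 15 are side branches.

Step 9 (key step). The most likely failure is poor face selection at the siloxyvinyl group, because the quaternary carbon is remote from the point of attack and the catalyst may not override the substrate. A second risk is stereomutation of the donor–acceptor cyclopropane by zwitterionic ring opening at the temperature needed for the hindered Cope step. The fallback moves stereocontrol from the catalyst to a covalently bound auxiliary. It sets out from 12 and 11 and returns at 18.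
- 12 is esterified with (R)-pantolactone (DCC, DMAP) to (R)-pantolactonyl 4-methylpent-3-enoate F1.
- Diazo transfer as in step 8 gives the diazo ester F2.
- F2 is decomposed with achiral Rh2(OOct)4 in pentane in the presence of 11, so that the α-alkoxycarbonyl auxiliary directs the cyclopropanation before the Cope step and gives the cycloadduct F3.
- Desilylation as in step 10 gives the keto enoate F4.
- Hydrogenation over Pd/C gives the saturated keto ester F5.
- LiOH/H2O2 at 0 °C removes the auxiliary and gives 18.

Step 18. The most likely failure is delivery of the proton to C8′ on the wrong face, possibly internally by the carboxylic acid on the C5′ arm, followed by slow correction. Acid-induced migration of the exocyclic alkene is a lesser risk. The fallback sets C8′ by equilibration at the aldehyde oxidation level instead of by enol ether protonation. It sets out from 27 and returns at 30.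
- Aqueous acetic acid in THF hydrolyses the methyl acetal to the lactol F8.
- TMSOTf/2,6-lutidine followed by aqueous work-up cleaves the tert-butyl ester to the lactol acid F9.
- F9 is warmed with PPTS and 4 Å molecular sieves in benzene. The open hydroxy aldehyde can epimerise at C8′, and dehydrative closure drains the equilibrium into 30, the less strained bicycle.

Step 19. The most likely failure is slow or unselective enolisation, since the aligned C4′ hydrogen is shielded by the axial carbobicycle. This could be followed by epimerisation at C6′ or fragmentation of the acylal enolate before oxidation. The fallback introduces the oxygen before the bicycle exists. It sets out from 27 and returns at 32.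
- The unhindered tert-butyl ester of 27 is enolised (LiN(i-Pr)2, −78 °C) and oxidised with enantiopure (camphorsulfonyl)oxaziridine, of the sense that gives 4′S, to the α-hydroxy ester F10.
- Acetylation gives the α-acetoxy ester F11.
- F11 is closed directly with a catalytic amount of camphorsulfonic acid in warm toluene (loss of methanol and isobutene) to 32. The C4′ epimer would be separated at that stage.

Step 13. The most likely failure is incomplete olefination of the hindered ketone, or enolisation instead of addition. The fallback replaces carbonyl olefination by addition and elimination (Peterson olefination). It sets out from 20 and returns at 21.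
- Me3SiCH2Li with CeCl3 in THF at −78 °C adds to the ketone and gives the β-hydroxysilane F7.
- KH in THF effects syn elimination to 21. The acetal tolerates both operations.

Step 5. The most likely failure is partial loss of the dimethyl acetal during hydrolysis of the ethoxydiene, or sluggish coupling at the triflate next to the quaternary carbon. The fallback builds the acetyl group by carbonylation and Grignard addition, with no acid. It sets out from 7 and returns at 10.
- Pd(OAc)2/Xantphos, CO (1 atm), MeNH(OMe)·HCl and Et3N in toluene at 80 °C give the N-methoxy-N-methylamide F6.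
- MeMgBr in THF at 0 °C converts F6 into 10.

## Further compounds

F1 | step 9 | (R)-4,4-dimethyl-2-oxotetrahydrofuran-3-yl 4-methylpent-3-enoate | CC(C)=CCC(=O)O[C@H]1C(=O)OCC1(C)C
F2 | step 9 | (R)-4,4-dimethyl-2-oxotetrahydrofuran-3-yl 2-diazo-4-methylpent-3-enoate | CC(C)=CC(=[N+]=[N-])C(=O)O[C@H]1C(=O)OCC1(C)C
F3 | step 9 | (R)-pantolactonyl ester analogue of 16 | O=C(O[C@H]3C(=O)OCC3(C)C)C1=CC(C)(C)[C@@H]2CC[C@@](C)(CC(OC)OC)C2=C(O[Si](C)(C)C(C)(C)C)C1
F4 | step 9 | (R)-pantolactonyl ester analogue of 17 | O=C1CC(C(=O)O[C@H]3C(=O)OCC3(C)C)=CC(C)(C)[C@@H]2CC[C@@](C)(CC(OC)OC)[C@H]12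
F5 | step 9 | (R)-pantolactonyl ester of 18 (C6 epimers) | O=C1CC(C(=O)O[C@H]3C(=O)OCC3(C)C)CC(C)(C)[C@@H]2CC[C@@](C)(CC(OC)OC)[C@H]12
F6 | step 5 | (S)-5-(2,2-dimethoxyethyl)-N-methoxy-N,5-dimethylcyclopent-1-ene-1-carboxamide | CON(C)C(=O)C1=CCC[C@@]1(C)CC(OC)OC
F7 | step 13 | 1-(2,2-dimethoxyethyl)-1,4,4-trimethyl-8-[(trimethylsilyl)methyl]decahydroazulen-8-ol (cis-fused) | C[Si](C)(C)CC1(O)CCCC(C)(C)[C@@H]2CC[C@@](C)(CC(OC)OC)[C@H]12
F8 | step 18 | methyl (2R)-4-Az-3-(2-tert-butoxy-2-oxoethyl)-5-hydroxytetrahydrofuran-2-carboxylate (2,3-trans) | C=C1CCCC(C)(C)[C@@H]2CC[C@@](C)(C3C(O)O[C@@H](C(=O)OC)[C@@H]3CC(=O)OC(C)(C)C)[C@H]12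
F9 | step 18 | 2-[(2R)-4-Az-5-hydroxy-2-(methoxycarbonyl)tetrahydrofuran-3-yl]acetic acid (2,3-trans) | C=C1CCCC(C)(C)[C@@H]2CC[C@@](C)(C3C(O)O[C@@H](C(=O)OC)[C@@H]3CC(=O)O)[C@H]12
F10 | step 19 | methyl (2R)-4-Az-3-(2-tert-butoxy-1-hydroxy-2-oxoethyl)-5-methoxytetrahydrofuran-2-carboxylate | C=C1CCCC(C)(C)[C@@H]2CC[C@@](C)(C3C(OC)O[C@@H](C(=O)OC)[C@@H]3[C@H](O)C(=O)OC(C)(C)C)[C@H]12
F11 | step 19 | methyl (2R)-3-(1-acetoxy-2-tert-butoxy-2-oxoethyl)-4-Az-5-methoxytetrahydrofuran-2-carboxylate | C=C1CCCC(C)(C)[C@@H]2CC[C@@](C)(C3C(OC)O[C@@H](C(=O)OC)[C@@H]3[C@H](OC(C)=O)C(=O)OC(C)(C)C)[C@H]12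
A1 | alternative 1 | methyl 4-Az-3-(2-tert-butoxy-2-oxoethyl)-5-methoxytetrahydrofuran-2-carboxylate, single stereoisomer | C=C1CCCC(C)(C)[C@@H]2CC[C@@](C)([C@@H]3[C@H](OC)O[C@@H](C(=O)OC)[C@@H]3CC(=O)OC(C)(C)C)[C@H]12
A2 | alternative 2 | methyl 2-Az-acetate | C=C1CCCC(C)(C)[C@@H]2CC[C@@](C)(CC(=O)OC)[C@H]12
A3 | alternative 2 | (R)-4-(tert-butyldimethylsilyloxy)cyclopent-2-en-1-one | O=C1C=C[C@H](O[Si](C)(C)C(C)(C)C)C1
A4 | alternative 2 | methyl 2-Az-2-[5-(tert-butyldimethylsilyloxy)-2-hydroxy-3-oxocyclopentyl]acetate | C=C1CCCC(C)(C)[C@@H]2CC[C@@](C)([C@H](C(=O)OC)[C@H]3[C@H](O[Si](C)(C)C(C)(C)C)CC(=O)[C@@H]3O)[C@H]12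
A5 | alternative 3 | methyl 3-(2-hydroxy-5-oxocyclopent-1-en-1-yl)-3,7-dimethyloct-6-enoate | CC(C)=CCC[C@@](C)(CC(=O)OC)C1=C(O)CCC1=O
A6 | alternative 3 | methyl 2-(1,4,4-trimethyl-5,8-dioxodecahydroazulen-1-yl)acetate (cis-fused) | O=C1CCC(=O)C(C)(C)[C@@H]2CC[C@@](C)(CC(=O)OC)[C@H]12
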